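**Retrosynthetic overview**
1. Target 20 ⇐ spirocyclobutanone bromohydrin 17 by light: Norrish type I cleavage and re-closure through oxygen expand the cyclobutanone into the tetrahydrofuran ring (as a 2-oxacyclopentylidene), and the cis tertiary OH captures the carbene carbon to close the oxetane, so both acetal C–O bonds and the acetal stereocentre form in one operation.
2. Enabling feature: in 17 the carbonyl C1 of the four-membered ring lies between C2 (an allylic CH carrying the isopropenyl group, so C1–C2 is the bond that breaks and oxygen enters there) and the quaternary spiro carbon C4, whose neighbour C9 in the cyclohexene ring carries a tertiary OH held cis to C1.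
3. 17 ⇐ 11 by O-silylation, Wohl–Ziegler bromination at C8, α-isopropenylation at C2 (aldol with an α-silyl ketone, then Peterson elimination) and desilylation.
4. 11 ⇐ alkenylcyclopropanol 9 by catalytic asymmetric epoxidation and semipinacol ring expansion (three- to four-membered ring), which sets C4 and C9 and places OH cis to C=O; 9 ⇐ alkenyl iodide 5 + cyclopropanone; 5 ⇐ 2,2-dimethylcyclohexane-1,3-dione.
5. Order of ring formation: cyclohexene (from the dione) → cyclopropanol → spirocyclobutanone → tetrahydrofuran and oxetane together.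

Key step: step 11

Assumption: in step 6 the antipode of the bishydroxamic acid ligand is the one that delivers oxygen to the alkene face leading to (1R,6R)-10; the sense of induction has to be assigned on the first run.
Assumption: 1-ethoxycyclopropan-1-ol (6) and 1-(trimethylsilyl)propan-2-one (14) are taken as commercial; 6 is otherwise made by methanolysis of commercial (1-ethoxycyclopropoxy)trimethylsilane.

Spiro numbering used below: C1 = C=O, C2, C3, C4 = spiro carbon, C5 = CMe2, C6 = CBr=, C7 = =CH, C8, C9 = C(Me)O.

**Step 1**
Reactants: 1 2,2-dimethylcyclohexane-1,3-dione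
Product: 2 3-bromo-2,2-dimethylcyclohex-3-en-1-one
Conditions: (PhO)3P (1.1 equiv), Br2 (1.1 equiv), Et3N (1.3 equiv), CH2Cl2, −60 °C → reflux
Reagents that add atoms: bromine, BrBr
Why: Vinyl bromide synthesis from an enolisable ketone with the triphenyl phosphite–bromine reagent (O-activation, then elimination); the two carbonyls are equivalent, the quaternary C2 allows the alkene to form only toward C4, and one equivalent of reagent limits double conversion.

**Step 2**
Reactants: 2 3-bromo-2,2-dimethylcyclohex-3-en-1-one
Product: 3 3-bromo-2,2,6-trimethylcyclohex-3-en-1-one (racemic)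
Conditions: LDA, THF, −78 °C; MeI, −78 → −20 °C
Reagents that add atoms: iodomethane, CI
Why: Kinetic enolate alkylation at C6, the only enolisable position; the new stereocentre need not be controlled because it becomes sp2 in step 4.

**Step 3**
Reactants: 3 3-bromo-2,2,6-trimethylcyclohex-3-en-1-one
Product: 4 (3-bromo-2,2,6-trimethylcyclohex-3-en-1-ylidene)hydrazine (racemic)
Conditions: N2H4·H2O (excess), Et3N, EtOH, reflux
Reagents that add atoms: hydrazine (as hydrate), NN
Why: Hydrazone condensation, driven by excess hydrazine because the ketone is flanked by a quaternary and a tertiary carbon; the vinyl bromide is inert.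

**Step 4**
Reactants: 4 (3-bromo-2,2,6-trimethylcyclohex-3-en-1-ylidene)hydrazine
Product: 5 1-bromo-5-iodo-4,6,6-trimethylcyclohexa-1,4-diene
Conditions: I2, 1,1,3,3-tetramethylguanidine, THF, 0 °C → rt
Reagents that add atoms: iodine, II
Why: Barton vinyl iodide synthesis (iodination of the hydrazone, loss of N2, loss of the only α-hydrogen), which suits hindered hydrazones and should give the tetrasubstituted alkenyl iodide.

**Step 5**
Reactants: 5 1-bromo-5-iodo-4,6,6-trimethylcyclohexa-1,4-diene; 6 1-ethoxycyclopropan-1-ol
Product: 9 1-(5-bromo-2,6,6-trimethylcyclohexa-1,4-dien-1-yl)cyclopropan-1-ol, via alkenylmagnesium chloride 7 (not isolated), via cyclopropanone 8 (not isolated)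
Conditions: 5, i-PrMgCl·LiCl, THF, 0 °C → rt; then 6 pre-treated with i-PrMgCl (THF, −78 → 0 °C), → 45 °C; aq NH4Cl
Reagents that add atoms: none
Why: Iodine–magnesium exchange with the turbo-Grignard reagent is selective for C–I over C–Br, and the alkenyl Grignard adds to cyclopropanone released in situ from the magnesium hemiketalate (the hemiketal route to 1-alkenylcyclopropanols).

**Step 6**
Reactants: 9 1-(5-bromo-2,6,6-trimethylcyclohexa-1,4-dien-1-yl)cyclopropan-1-ol
Product: 11 (4S,9R)-6-bromo-9-hydroxy-5,5,9-trimethylspiro[3.5]non-6-en-1-one, via epoxy cyclopropanol 10 (not isolated)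
Conditions: WO2(acac)2 (5 mol%), chiral C2-symmetric bishydroxamic acid ligand (6 mol%), 30% aq H2O2, NaCl, CH2Cl2, rt
Reagents that add atoms: hydrogen peroxide, OO
Why: Hydroxyl-directed catalytic asymmetric epoxidation of the tertiary allylic (cyclopropyl) alcohol followed by semipinacol ring expansion of the 2,3-epoxy alcohol: the catalyst selects the alkene face, the cyclopropane carbon migrates anti to the breaking C–O bond, so C4 and C9 are set together with the C9 hydroxyl cis to the new carbonyl, and the electron-poor bromoalkene is not epoxidised.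

**Step 7**
Reactants: 11 (4S,9R)-6-bromo-9-hydroxy-5,5,9-trimethylspiro[3.5]non-6-en-1-one
Product: 12 (4S,9R)-6-bromo-5,5,9-trimethyl-9-(triethylsilyloxy)spiro[3.5]non-6-en-1-one
Conditions: TESOTf, 2,6-lutidine, CH2Cl2, −78 → 0 °C
Reagents that add atoms: triethylsilyl trifluoromethanesulfonate, CC[Si](CC)(CC)OS(=O)(=O)C(F)(F)F
Why: Silylation of the tertiary β-hydroxyl with a silyl triflate; it prevents retro-aldol cleavage in step 9 and supplies the bulky group that steers steps 8 and 9.

**Step 8**
Reactants: 12 (4S,9R)-6-bromo-5,5,9-trimethyl-9-(triethylsilyloxy)spiro[3.5]non-6-en-1-one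
Product: 13 (4S,8S,9S)-6,8-dibromo-5,5,9-trimethyl-9-(triethylsilyloxy)spiro[3.5]non-6-en-1-one
Conditions: NBS, AIBN (cat.), K2CO3, PhCF3, 80 °C
Reagents that add atoms: N-bromosuccinimide, O=C1CCC(=O)N1Br
Why: Wohl–Ziegler allylic bromination; C8 carries the only allylic hydrogens, the delocalised radical should be brominated at C8 and not at the hindered bromine-bearing C6, and bromine should be delivered anti to the OSiEt3 group on C9, which sets C8.

**Step 9**
Reactants: 13 (4S,8S,9S)-6,8-dibromo-5,5,9-trimethyl-9-(triethylsilyloxy)spiro[3.5]non-6-en-1-one; 14 1-(trimethylsilyl)propan-2-one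
Product: 16 (2R,4S,8S,9S)-6,8-dibromo-5,5,9-trimethyl-2-(prop-1-en-2-yl)-9-(triethylsilyloxy)spiro[3.5]non-6-en-1-one, via β-hydroxysilane 15 (not isolated)
Conditions: LiHMDS, THF, −78 °C; 14, −78 °C; AcOH quench; then TsOH·H2O (10 mol%), CH2Cl2, 0 °C
Reagents that add atoms: none
Why: Aldol addition of the lithium enolate (C2 is the only enolisable carbon, and the allylic bromide has no β-hydrogen for E2) to the α-silyl ketone followed by acid-promoted Peterson elimination, the α-silyl carbonyl acting as an alkenyl cation equivalent so that the alkene can form only toward CH2; the electrophile should approach C2 anti to the C9 arm bearing OSiEt3, which sets C2.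

**Step 10**
Reactants: 16 (2R,4S,8S,9S)-6,8-dibromo-5,5,9-trimethyl-2-(prop-1-en-2-yl)-9-(triethylsilyloxy)spiro[3.5]non-6-en-1-one
Product: 17 (2R,4S,8S,9S)-6,8-dibromo-9-hydroxy-5,5,9-trimethyl-2-(prop-1-en-2-yl)spiro[3.5]non-6-en-1-one
Conditions: HF·pyridine, THF/pyridine, 0 °C → rt
Reagents that add atoms: none
Why: Fluoride cleavage of the silyl ether under buffered, non-basic conditions, so that the trans-bromohydrin does not close to an epoxide and the β-hydroxy ketone does not undergo retro-aldol cleavage.

**Step 11**
Reactants: 17 (2R,4S,8S,9S)-6,8-dibromo-9-hydroxy-5,5,9-trimethyl-2-(prop-1-en-2-yl)spiro[3.5]non-6-en-1-one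
Product: 20 CNP0141320.1 (1S,3R,5S,7S,8S)-8,10-dibromo-7,11,11-trimethyl-3-(prop-1-en-2-yl)-4,6-dioxatricyclo[5.4.0.0(1,5)]undec-9-ene, via acyl–allyl biradical 18 (not isolated), via oxacarbene 19 (not isolated)
Conditions: hν (λ ≥ 300 nm, Pyrex, 350 nm lamps), degassed benzene (0.005 M), solid NaHCO3, 10 °C
Reagents that add atoms: none
Why: Proposed new method: n→π* excitation of the β,γ-unsaturated cyclobutanone causes Norrish type I cleavage of the allylic C1–C2 bond to biradical 18, which re-closes through the acyl oxygen at C2 with retention (the photochemical ring expansion of cyclobutanones) to the 2-oxacyclopentylidene 19, so the four-membered ring becomes the tetrahydrofuran by insertion of one oxygen atom. The carbene carbon of 19 is then protonated by the C9 tertiary hydroxyl held cis on the neighbouring carbon and the resulting contact ion pair collapses (formal intramolecular O–H insertion, 4-exo-trig C–O closure), which closes the oxetane and gives the bis-acetal 20. The closest known reactions are the ring expansion of cyclobutanones to 2-alkoxytetrahydrofurans with alcohol trapping and the intramolecular capture of such oxacarbenes by tethered hydroxyls to five- and six-membered acetals; capture by a β-hydroxyl to a four-membered acetal is the new element. The only new stereocentre, the acetal carbon, is fixed by the cis ring fusion imposed by the C4–C9 bond, and C2 is carried over with retention. The step needs C1–C2 over C1–C4 cleavage (secured by allylic stabilisation from the isopropenyl group, while the quaternary C4 also excludes a carbene 1,2-hydrogen shift), oxacarbene formation over 1,3-acyl shift (the shift isomer is a β,γ-enone that re-enters the same biradical manifold on continued irradiation, whereas capture is irreversible) and ring closure over Grob-type cleavage of C4–C9 (favoured in a non-polar solvent at low temperature); light of ≥300 nm leaves both C–Br bonds unexcited.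

**Compound list**
1 | 2,2-dimethylcyclohexane-1,3-dione | CC1(C)C(=O)CCCC1=O | starting material
2 | 3-bromo-2,2-dimethylcyclohex-3-en-1-one | O=C1CCC=C(Br)C1(C)C | intermediate
3 | 3-bromo-2,2,6-trimethylcyclohex-3-en-1-one (racemic; C6 is removed in step 4) | O=C1C(C)CC=C(Br)C1(C)C | intermediate
4 | (3-bromo-2,2,6-trimethylcyclohex-3-en-1-ylidene)hydrazine (racemic) | NN=C1C(C)CC=C(Br)C1(C)C | intermediate
5 | 1-bromo-5-iodo-4,6,6-trimethylcyclohexa-1,4-diene | IC1=C(C)CC=C(Br)C1(C)C | intermediate
6 | 1-ethoxycyclopropan-1-ol (cyclopropanone ethyl hemiketal) | CCOC1(O)CC1 | starting material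
7 | (5-bromo-2,6,6-trimethylcyclohexa-1,4-dien-1-yl)magnesium chloride | Cl[Mg]C1=C(C)CC=C(Br)C1(C)C | intermediate (not isolated)
8 | cyclopropanone | O=C1CC1 | intermediate (not isolated)
9 | 1-(5-bromo-2,6,6-trimethylcyclohexa-1,4-dien-1-yl)cyclopropan-1-ol | OC1(CC1)C2=C(C)CC=C(Br)C2(C)C | intermediate
10 | 1-[(1R,6R)-3-bromo-2,2,6-trimethyl-7-oxabicyclo[4.1.0]hept-3-en-1-yl]cyclopropan-1-ol | OC1(CC1)[C@@]23O[C@]2(C)CC=C(Br)C3(C)C | intermediate (not isolated)
11 | (4S,9R)-6-bromo-9-hydroxy-5,5,9-trimethylspiro[3.5]non-6-en-1-one (OH cis to C=O) | C1C[C@@]2(C1=O)[C@](C)(O)CC=C(Br)C2(C)C | intermediate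
12 | (4S,9R)-6-bromo-5,5,9-trimethyl-9-(triethylsilyloxy)spiro[3.5]non-6-en-1-one | C1C[C@@]2(C1=O)[C@](C)(O[Si](CC)(CC)CC)CC=C(Br)C2(C)C | intermediate
13 | (4S,8S,9S)-6,8-dibromo-5,5,9-trimethyl-9-(triethylsilyloxy)spiro[3.5]non-6-en-1-one (C8–Br trans to C9–O) | C1C[C@@]2(C1=O)[C@](C)(O[Si](CC)(CC)CC)[C@@H](Br)C=C(Br)C2(C)C | intermediate
14 | 1-(trimethylsilyl)propan-2-one | CC(=O)C[Si](C)(C)C | starting material
15 | (2R,4S,8S,9S)-6,8-dibromo-2-[2-hydroxy-1-(trimethylsilyl)propan-2-yl]-5,5,9-trimethyl-9-(triethylsilyloxy)spiro[3.5]non-6-en-1-one (both carbinol epimers) | C[Si](C)(C)CC(C)(O)[C@H]1C[C@@]2(C1=O)[C@](C)(O[Si](CC)(CC)CC)[C@@H](Br)C=C(Br)C2(C)C | intermediate (not isolated)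
16 | (2R,4S,8S,9S)-6,8-dibromo-5,5,9-trimethyl-2-(prop-1-en-2-yl)-9-(triethylsilyloxy)spiro[3.5]non-6-en-1-one | C=C(C)[C@H]1C[C@@]2(C1=O)[C@](C)(O[Si](CC)(CC)CC)[C@@H](Br)C=C(Br)C2(C)C | intermediate
17 | (2R,4S,8S,9S)-6,8-dibromo-9-hydroxy-5,5,9-trimethyl-2-(prop-1-en-2-yl)spiro[3.5]non-6-en-1-one (isopropenyl cis to the CMe2 arm) | C=C(C)[C@H]1C[C@@]2(C1=O)[C@](C)(O)[C@@H](Br)C=C(Br)C2(C)C | intermediate
18 | acyl–allyl 1,4-biradical from C1–C2 cleavage of 17 | C=C(C)[CH]C[C@@]1([C]=O)[C@](C)(O)[C@@H](Br)C=C(Br)C1(C)C | intermediate (not isolated)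
19 | 2-oxacyclopentylidene (oxacarbene) spiro-fused to the bromohydrin ring | C=C(C)[C@H]1C[C@@]2([C]O1)[C@](C)(O)[C@@H](Br)C=C(Br)C2(C)C | intermediate (not isolated)
20 | CNP0141320.1, (1S,3R,5S,7S,8S)-8,10-dibromo-7,11,11-trimethyl-3-(prop-1-en-2-yl)-4,6-dioxatricyclo[5.4.0.0(1,5)]undec-9-ene | C=C(C)[C@H]1C[C@@]23[C@@H](O1)O[C@]2(C)[C@@H](Br)C=C(Br)C3(C)C | target

**Step count and risks**
Total step count: 11. Longest linear sequence: 11 steps (1 → 20).

Steps most likely to fail:

1. Step 11 (proposed new method). The oxacarbene may revert to the ketone, lose CO or drain into 1,3-acyl shift faster than the hydroxyl adds, or the capture intermediate may cleave the C4–C9 bond instead of closing the four-membered ring. The fallback uses known chemistry, sets out from 17 and returns at 20. Irradiation of 17 in MeCN/H2O traps the oxacarbene with water, the established intermolecular version, and should give lactol F1 (anomers). Acetylation (Ac2O, pyridine; the tertiary OH stays free) gives anomeric acetate F2. TMSOTf (cat.) with 2,6-di-tert-butyl-4-methylpyridine in CH2Cl2 at −78 °C then ionises the acetate, and the cis tertiary hydroxyl closes the oxetane by intramolecular acetal exchange at the anomeric centre, the closure type used for anhydro sugars, to give 20.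

2. Step 6. Enantiofacial discrimination may be poor, or turnover slow, at a tetrasubstituted alkene flanked by a quaternary carbon; oxidative opening of the cyclopropanol may compete. The fallback sets out from 9 and returns at 11. Achiral hydroxyl-directed epoxidation and ring expansion (VO(acac)2, t-BuOOH, CH2Cl2) gives racemic hydroxy ketone F3, which is resolved by preparative chiral SFC to give 11; the relative configuration is still fixed by the anti migration.

3. Step 9. Proton transfer from the α-silyl ketone to the enolate may outrun carbonyl addition, the aldolate may undergo retro-aldol before elimination, or the electrophile may approach the wrong face. The fallback sets out from 13 and returns at 16. LiHMDS/TMSCl (THF, −78 °C) gives trimethylsilyl enol ether F4, which is alkenylated directly with isopropenyl(mesityl)iodonium triflate under copper(I) catalysis (CH2Cl2, rt); this copper-catalysed electrophilic alkenylation of an enol silane replaces the aldol–elimination sequence and gives 16.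

**Further compounds**
F1 | step 11 | lactol: 2-hydroxytetrahydrofuran from water trapping of oxacarbene 19 (anomeric mixture) | C=C(C)[C@H]1C[C@@]2(C(O)O1)[C@](C)(O)[C@@H](Br)C=C(Br)C2(C)C
F2 | step 11 | anomeric acetate of F1 | C=C(C)[C@H]1C[C@@]2(C(OC(C)=O)O1)[C@](C)(O)[C@@H](Br)C=C(Br)C2(C)C
F3 | step 6 | racemic 6-bromo-9-hydroxy-5,5,9-trimethylspiro[3.5]non-6-en-1-one (OH cis to C=O; both enantiomers) | C1C[C@@]2(C1=O)[C@](C)(O)CC=C(Br)C2(C)C.C1C[C@]2(C1=O)[C@@](C)(O)CC=C(Br)C2(C)C
F4 | step 9 | trimethylsilyl enol ether of 13 | C[Si](C)(C)OC1=CC[C@]12[C@](C)(O[Si](CC)(CC)CC)[C@@H](Br)C=C(Br)C2(C)C
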